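**Retrosynthetic overview**

1. The acid comes from its ethyl ester 24. The ester is cut at C2'–C3' of the side chain (sp3–sp2 Negishi coupling) into the chroman-2-ylethyl iodide 16 and the (6E)-vinyl iodide (2Z)-enoate 22, which is made from pent-4-yn-1-ol by carboalumination–iodination and Still–Gennari olefination.
2. Feature used: ring A (the benzene ring) carries oxygen on C8a (ring oxygen O1) and on C6 (the methoxy oxygen), para to each other. The chromane is therefore the aromatised form of a cyclohexa-2,5-dienone whose C8a is a spiro carbon bearing O1 and the ring methylene C4.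
3. Key disconnection C4–C4a: chromanol 13 goes back to the 1-oxaspiro[4.5]deca-6,9-dien-8-one 12, which rearranges by a dienone–phenol 1,2-shift of C4.
4. 12 comes from phenol 11 by oxidative spirocyclisation through its tertiary hydroxyl. That carbinol carbon (the future C2) is set by Sharpless epoxidation and hydride opening of allylic alcohol 7, built from 4-bromo-3-methylphenol by Heck and Horner–Wadsworth–Emmons reactions.
5. Ring order: the benzene ring is bought, the spiro oxolane is closed in step 9, and it is expanded to the dihydropyran ring B in step 10.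

Key step: step 10

Remark: 12 is formed and used as a mixture of its two C5 epimers (one is drawn), because C5 becomes the trigonal carbon C8a in step 10.
Remark: the descriptor of the quaternary carbon reads S in 8–16 and 23 and R in 24 and 25 only because the CIP ranking of its substituents changes; none of its bonds is broken after step 5.

**Route**

Step 1
Reactants: 1 4-bromo-3-methylphenol
Product: 2 4-(benzyloxy)-1-bromo-2-methylbenzene
Conditions: BnBr, K2CO3, acetone, reflux
Reagents that add atoms: benzyl bromide, BrCc1ccccc1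
Why: Williamson ether synthesis on the phenoxide; the benzyl ether should survive the hot basic Heck medium, the aluminium hydrides and the titanium catalyst, and it can be removed by hydrogenolysis at a stage where no alkene is present.

Step 2
Reactants: 2 4-(benzyloxy)-1-bromo-2-methylbenzene; 3 but-3-en-2-ol (racemic)
Product: 4 4-[4-(benzyloxy)-2-methylphenyl]butan-2-one
Conditions: Pd(OAc)2 (3 mol %), P(o-tol)3 (6 mol %), NaHCO3, DMF, 110 °C
Reagents that add atoms: none
Why: Heck arylation of a secondary allylic alcohol, in which the arylpalladium species adds to the terminal alkene carbon and β-hydride elimination toward the carbinol carbon followed by tautomerisation should give the saturated methyl ketone.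

Step 3
Reactants: 4 4-[4-(benzyloxy)-2-methylphenyl]butan-2-one; 5 triethyl phosphonoacetate
Product: 6 ethyl (2E)-5-[4-(benzyloxy)-2-methylphenyl]-3-methylpent-2-enoate
Conditions: NaH, THF, 0 °C → 50 °C; minor (Z)-ester removed by chromatography
Reagents that add atoms: none
Why: Horner–Wadsworth–Emmons olefination, which with a methyl ketone should favour the (E)-enoate; the (Z)-ester has to be removed because it would later give the opposite configuration at the quaternary carbon.

Step 4
Reactants: 6 ethyl (2E)-5-[4-(benzyloxy)-2-methylphenyl]-3-methylpent-2-enoate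
Product: 7 (2E)-5-[4-(benzyloxy)-2-methylphenyl]-3-methylpent-2-en-1-ol
Conditions: iBu2AlH (2.5 equiv), CH2Cl2, −78 °C → 0 °C
Reagents that add atoms: none
Why: 1,2-reduction of an α,β-unsaturated ester to the allylic alcohol by an aluminium hydride, which leaves the alkene geometry and the benzyl ether untouched.

Step 5
Reactants: 7 (2E)-5-[4-(benzyloxy)-2-methylphenyl]-3-methylpent-2-en-1-ol
Product: 8 [(2S,3S)-3-{2-[4-(benzyloxy)-2-methylphenyl]ethyl}-3-methyloxiran-2-yl]methanol
Conditions: Ti(OiPr)4 (10 mol %), L-(+)-diethyl tartrate (12 mol %), t-BuOOH, 4 Å molecular sieves, CH2Cl2, −20 °C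
Reagents that add atoms: tert-butyl hydroperoxide, CC(C)(C)OO
Why: Sharpless asymmetric epoxidation, in which the titanium tartrate catalyst binds the allylic hydroxyl and transfers the peroxide oxygen to one alkene face; with L-(+)-diethyl tartrate an (E)-3,3-disubstituted allylic alcohol of the geraniol type should give the (2S,3S)-epoxide, whose C3 becomes C2 of the chromane.

Step 6
Reactants: 8 [(2S,3S)-3-{2-[4-(benzyloxy)-2-methylphenyl]ethyl}-3-methyloxiran-2-yl]methanol
Product: 9 (3S)-5-[4-(benzyloxy)-2-methylphenyl]-3-methylpentane-1,3-diol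
Conditions: NaAlH2(OCH2CH2OMe)2, THF, 0 °C → rt
Reagents that add atoms: none
Why: Regioselective reductive opening of a 2,3-epoxy alcohol, in which hydride is delivered from the alkoxyaluminate on the primary oxygen to the less substituted C2, so the 1,3-diol should form while the C3–O bond and its configuration stay intact.

Step 7
Reactants: 9 (3S)-5-[4-(benzyloxy)-2-methylphenyl]-3-methylpentane-1,3-diol
Product: 10 (3S)-5-[4-(benzyloxy)-2-methylphenyl]-3-hydroxy-3-methylpentyl pivalate
Conditions: PivCl, pyridine, CH2Cl2, 0 °C
Reagents that add atoms: pivaloyl chloride, CC(C)(C)C(Cl)=O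
Why: Chemoselective acylation, in which the hindered acid chloride esterifies the primary hydroxyl only and leaves the tertiary hydroxyl free as the nucleophile for the spirocyclisation.

Step 8
Reactants: 10 (3S)-5-[4-(benzyloxy)-2-methylphenyl]-3-hydroxy-3-methylpentyl pivalate
Product: 11 (3S)-3-hydroxy-5-(4-hydroxy-2-methylphenyl)-3-methylpentyl pivalate
Conditions: H2 (1 atm), Pd/C (10 % palladium on carbon), EtOAc, rt
Reagents that add atoms: none
Why: Hydrogenolysis of a benzyl aryl ether, which should free the phenol without touching the ester or the tertiary alcohol, no alkene being present.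

Step 9
Reactants: 11 (3S)-3-hydroxy-5-(4-hydroxy-2-methylphenyl)-3-methylpentyl pivalate
Product: 12 2-[(2S)-2,6-dimethyl-8-oxo-1-oxaspiro[4.5]deca-6,9-dien-2-yl]ethyl pivalate (both C5 epimers)
Conditions: PhI(OAc)2 (1.1 equiv), (CF3)2CHOH, 0 °C
Reagents that add atoms: none
Why: Oxidative dearomatisation of a 4-(3-hydroxyalkyl)phenol by a trivalent iodine reagent, in which the phenol exchanges an acetate on iodine and the tertiary hydroxyl attacks the para carbon in a 5-exo mode as iodobenzene leaves, so the spiro ether should form in a non-nucleophilic solvent.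

Step 10
Reactants: 12 2-[(2S)-2,6-dimethyl-8-oxo-1-oxaspiro[4.5]deca-6,9-dien-2-yl]ethyl pivalate
Product: 13 2-[(2S)-6-hydroxy-2,8-dimethylchroman-2-yl]ethyl pivalate
Conditions: BF3·OEt2 (30 mol %), CH2Cl2, −20 °C → rt
Reagents that add atoms: none
Why: Dienone–phenol rearrangement: BF3 binds the C8 carbonyl oxygen and creates a hydroxypentadienyl-type cation with positive charge on C6 and C10, the ring methylene C4 shifts from the spiro carbon C5 to the hydrogen-bearing C10, the cation left on C5 is an oxocarbenium ion stabilised by O1, and loss of the C10 proton gives the arene with the free C6 phenol. The closest known reaction type is the acid-promoted rearrangement of 4-alkoxy-4-alkylcyclohexa-2,5-dienones and of 1-oxaspiro[4.5]deca-6,9-dien-8-ones to hydroquinone monoethers and chroman-6-ols. The dihydropyran ring is closed by ring expansion of the oxolane through this 1,2-alkyl shift (five to six members, new bond C4–C4a) and not by an exo or endo cyclisation. No stereocentre is created: C5 becomes the trigonal C8a, so both epimers of 12 converge, and C2 keeps the configuration from step 5 because the O1–C2 bond is not broken. The step needs carbon and not oxygen to migrate, which should hold because only the carbon shift leaves an oxygen-stabilised cation, and it needs migration to C10 and not to the methyl-bearing C6, which should hold because only the C10 adduct can aromatise by proton loss while a shift to C6 is reversible. The pivalate keeps the side-chain oxygen from trapping the oxocarbenium ion, and the low temperature and substoichiometric Lewis acid limit ionisation of the tertiary O1–C2 bond.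

Step 11
Reactants: 13 2-[(2S)-6-hydroxy-2,8-dimethylchroman-2-yl]ethyl pivalate
Product: 14 2-[(2S)-6-methoxy-2,8-dimethylchroman-2-yl]ethyl pivalate
Conditions: MeI, K2CO3, acetone, reflux
Reagents that add atoms: iodomethane, CI
Why: Williamson O-methylation of the only acidic hydroxyl, the C6 phenol; the pivalate is inert to carbonate.

Step 12
Reactants: 14 2-[(2S)-6-methoxy-2,8-dimethylchroman-2-yl]ethyl pivalate
Product: 15 2-[(2S)-6-methoxy-2,8-dimethylchroman-2-yl]ethanol
Conditions: LiAlH4, THF, 0 °C
Reagents that add atoms: none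
Why: Reductive cleavage of the hindered ester by an aluminium hydride, which should free the primary alcohol without affecting the aryl ethers.

Step 13
Reactants: 15 2-[(2S)-6-methoxy-2,8-dimethylchroman-2-yl]ethanol
Product: 16 (2S)-2-(2-iodoethyl)-6-methoxy-2,8-dimethylchromane
Conditions: I2, PPh3, imidazole, CH2Cl2, 0 °C → rt
Reagents that add atoms: iodine, II
Why: Appel-type iodination, in which the alkoxyphosphonium ion of the unhindered primary alcohol is displaced by iodide in an SN2 reaction.

Step 14
Reactants: 17 pent-4-yn-1-ol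
Product: 19 (4E)-5-iodo-4-methylpent-4-en-1-ol, via (E)-alkenylalane 18 (not isolated)
Conditions: AlMe3 (3 equiv), Cp2ZrCl2 (25 mol %), CH2Cl2, 0 °C → rt; then I2, THF, −30 °C; aq. K2CO3
Reagents that add atoms: trimethylaluminium, C[Al](C)C; iodine, II
Why: Zirconium-catalysed methylalumination of a terminal alkyne (Negishi carboalumination), a syn addition that places methyl on the internal carbon, followed by iodinolysis of the C–Al bond with retention, so the (E)-vinyl iodide should form as a single isomer.

Step 15
Reactants: 19 (4E)-5-iodo-4-methylpent-4-en-1-ol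
Product: 20 (4E)-5-iodo-4-methylpent-4-enal
Conditions: PhI(OAc)2 (1.1 equiv), TEMPO (10 mol %), CH2Cl2, rt
Reagents that add atoms: none
Why: Oxoammonium-mediated oxidation of a primary alcohol to the aldehyde, which stops at the aldehyde and should not touch the vinyl iodide.

Step 16
Reactants: 20 (4E)-5-iodo-4-methylpent-4-enal; 21 ethyl 2-[bis(2,2,2-trifluoroethoxy)phosphoryl]propanoate
Product: 22 ethyl (2Z,6E)-7-iodo-2,6-dimethylhepta-2,6-dienoate
Conditions: KN(SiMe3)2, 18-crown-6, THF, −78 °C; then 20
Reagents that add atoms: none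
Why: Still–Gennari olefination, in which the electron-poor bis(trifluoroethyl) phosphonate under dissociating conditions eliminates fast from the kinetic adduct and should give the (Z)-trisubstituted enoate.

Step 17
Reactants: 16 (2S)-2-(2-iodoethyl)-6-methoxy-2,8-dimethylchromane; 22 ethyl (2Z,6E)-7-iodo-2,6-dimethylhepta-2,6-dienoate
Product: 24 ethyl (2Z,6E)-9-[(2R)-6-methoxy-2,8-dimethylchroman-2-yl]-2,6-dimethylnona-2,6-dienoate, via alkylzinc iodide 23 (not isolated)
Conditions: Zn dust (I2-activated), N,N-dimethylacetamide, rt; then 22, PdCl2(dppf) (5 mol %), rt → 40 °C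
Reagents that add atoms: none
Why: Negishi coupling, in which zinc inserts into the primary C–I bond (the ring oxygen is γ to zinc, so no β-alkoxide elimination is possible) and palladium joins the alkylzinc to the vinyl iodide with retention of the alkene geometry, the ester being inert to the organozinc.

Step 18
Reactants: 24 ethyl (2Z,6E)-9-[(2R)-6-methoxy-2,8-dimethylchroman-2-yl]-2,6-dimethylnona-2,6-dienoate
Product: 25 (2Z,6E)-9-[(2R)-6-methoxy-2,8-dimethylchroman-2-yl]-2,6-dimethylnona-2,6-dienoic acid
Conditions: LiOH, THF/MeOH/H2O, rt; then 1 M HCl to pH 3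
Reagents that add atoms: lithium hydroxide, [Li+].[OH-]
Why: Saponification of the ethyl ester by acyl–oxygen cleavage at room temperature, mild enough that the (Z)-enoate should not isomerise.

**Compound list**

1 | 4-bromo-3-methylphenol | Cc1cc(O)ccc1Br | starting material
2 | 4-(benzyloxy)-1-bromo-2-methylbenzene | Cc1cc(OCc2ccccc2)ccc1Br | intermediate
3 | but-3-en-2-ol (racemic) | CC(O)C=C | starting material
4 | 4-[4-(benzyloxy)-2-methylphenyl]butan-2-one | CC(=O)CCc1ccc(OCc2ccccc2)cc1C | intermediate
5 | triethyl phosphonoacetate | CCOC(=O)CP(=O)(OCC)OCC | starting material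
6 | ethyl (2E)-5-[4-(benzyloxy)-2-methylphenyl]-3-methylpent-2-enoate | CCOC(=O)/C=C(\C)CCc1ccc(OCc2ccccc2)cc1C | intermediate
7 | (2E)-5-[4-(benzyloxy)-2-methylphenyl]-3-methylpent-2-en-1-ol | OC/C=C(\C)CCc1ccc(OCc2ccccc2)cc1C | intermediate
8 | [(2S,3S)-3-{2-[4-(benzyloxy)-2-methylphenyl]ethyl}-3-methyloxiran-2-yl]methanol | Cc1cc(OCc2ccccc2)ccc1CC[C@]1(C)O[C@H]1CO | intermediate
9 | (3S)-5-[4-(benzyloxy)-2-methylphenyl]-3-methylpentane-1,3-diol | Cc1cc(OCc2ccccc2)ccc1CC[C@@](C)(CCO)O | intermediate
10 | (3S)-5-[4-(benzyloxy)-2-methylphenyl]-3-hydroxy-3-methylpentyl pivalate | Cc1cc(OCc2ccccc2)ccc1CC[C@@](C)(CCOC(=O)C(C)(C)C)O | intermediate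
11 | (3S)-3-hydroxy-5-(4-hydroxy-2-methylphenyl)-3-methylpentyl pivalate | Cc1cc(O)ccc1CC[C@@](C)(CCOC(=O)C(C)(C)C)O | intermediate
12 | 2-[(2S)-2,6-dimethyl-8-oxo-1-oxaspiro[4.5]deca-6,9-dien-2-yl]ethyl pivalate, mixture of C5 epimers, (2S,5R) epimer drawn | CC1=CC(=O)C=C[C@]12CC[C@@](C)(CCOC(=O)C(C)(C)C)O2 | intermediate
13 | 2-[(2S)-6-hydroxy-2,8-dimethylchroman-2-yl]ethyl pivalate | Cc1cc(O)cc2CC[C@@](C)(CCOC(=O)C(C)(C)C)Oc12 | intermediate
14 | 2-[(2S)-6-methoxy-2,8-dimethylchroman-2-yl]ethyl pivalate | COc1cc(C)c2c(c1)CC[C@@](C)(CCOC(=O)C(C)(C)C)O2 | intermediate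
15 | 2-[(2S)-6-methoxy-2,8-dimethylchroman-2-yl]ethanol | COc1cc(C)c2c(c1)CC[C@@](C)(CCO)O2 | intermediate
16 | (2S)-2-(2-iodoethyl)-6-methoxy-2,8-dimethylchromane | COc1cc(C)c2c(c1)CC[C@@](C)(CCI)O2 | intermediate
17 | pent-4-yn-1-ol | C#CCCCO | starting material
18 | dimethylaluminium (4E)-5-(dimethylalumanyl)-4-methylpent-4-en-1-olate [(E)-alkenylalane] | C[Al](C)/C=C(\C)CCCO[Al](C)C | intermediate (not isolated)
19 | (4E)-5-iodo-4-methylpent-4-en-1-ol | OCCC/C(C)=C/I | intermediate
20 | (4E)-5-iodo-4-methylpent-4-enal | O=CCC/C(C)=C/I | intermediate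
21 | ethyl 2-[bis(2,2,2-trifluoroethoxy)phosphoryl]propanoate | CCOC(=O)C(C)P(=O)(OCC(F)(F)F)OCC(F)(F)F | starting material
22 | ethyl (2Z,6E)-7-iodo-2,6-dimethylhepta-2,6-dienoate | CCOC(=O)/C(C)=C\CC/C(C)=C/I | intermediate
23 | {2-[(2S)-6-methoxy-2,8-dimethylchroman-2-yl]ethyl}zinc iodide | COc1cc(C)c2c(c1)CC[C@@](C)(CC[Zn]I)O2 | intermediate (not isolated)
24 | ethyl (2Z,6E)-9-[(2R)-6-methoxy-2,8-dimethylchroman-2-yl]-2,6-dimethylnona-2,6-dienoate | COc1cc(C)c2c(c1)CC[C@@](C)(CC/C=C(\C)CC/C=C(/C)C(=O)OCC)O2 | intermediate
25 | (2Z,6E)-9-[(2R)-6-methoxy-2,8-dimethylchroman-2-yl]-2,6-dimethylnona-2,6-dienoic acid (CNP0171841.1) | COc1cc(C)c2c(c1)CC[C@@](C)(CC/C=C(\C)CC/C=C(/C)C(=O)O)O2 | target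

**Step count**

Total steps: 18. Longest linear sequence: 15 (steps 1–13, 17 and 18); steps 14–16 make the side-chain fragment.

**Steps most likely to fail**

Step 10 (key step). The 1,2-shift could take the wrong course, with oxygen migrating in place of carbon or the methylene moving toward the methyl-bearing C6. The Lewis acid could also ionise the tertiary O1–C2 bond, opening the spiro ether and eroding the configuration at C2. The fallback builds the chromane by an enantioselective Wacker-type oxypalladation, not by dearomatisation, and so also replaces step 9. It sets out from but-3-en-2-ol (3). Purchased 4-methoxy-2-methylphenol F1 is iodinated ortho to the hydroxyl (N-iodosuccinimide, MeCN) to 2-iodo-4-methoxy-6-methylphenol F2. Heck reaction of F2 with 3 (Pd(OAc)2, NaHCO3, Bu4NCl, DMF) should give 4-(2-hydroxy-5-methoxy-3-methylphenyl)butan-2-one F3, in equilibrium with its cyclic hemiketal. Wittig methylenation (Ph3P=CH2 in excess, THF) should give 4-methoxy-2-methyl-6-(3-methylbut-3-en-1-yl)phenol F4. The domino oxypalladation–methoxycarbonylation (Pd(OCOCF3)2, the enantiomer of the binaphthyl bis(4-benzyloxazoline) ligand Bn-BOXAX that delivers the (S)-product, p-benzoquinone, CO, MeOH) should then give methyl 2-[(2S)-6-methoxy-2,8-dimethylchroman-2-yl]acetate F5. Reduction of F5 with LiAlH4 gives alcohol 15, where the route is rejoined before step 13.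

Step 17. Zinc insertion may stall, or the alkylzinc may be protonated or homocoupled before it transmetalates, so that the sp3–sp2 bond does not form. The fallback is a B-alkyl Suzuki–Miyaura coupling and sets out from iodide 16. Lithium–iodine exchange (t-BuLi, Et2O, −78 °C) gives {2-[(2R)-6-methoxy-2,8-dimethylchroman-2-yl]ethyl}lithium F6. Trapping with B-methoxy-9-borabicyclo[3.3.1]nonane gives lithium B-{2-[(2R)-6-methoxy-2,8-dimethylchroman-2-yl]ethyl}-B-methoxy-9-borabicyclo[3.3.1]nonan-9-uide F7. F7 is coupled in the same flask with vinyl iodide 22 (PdCl2(dppf), aqueous K3PO4, DMF, rt) and should give ester 24, where the route is rejoined before step 18.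

Step 3. The olefination of the methyl ketone may give a poorly separable E/Z mixture. Any (Z)-ester carried forward is epoxidised to the opposite configuration at the quaternary carbon and lowers the enantiomeric purity of all later compounds. The fallback fixes the geometry by carbometalation and replaces steps 3 and 4. It sets out from ketone 4. The kinetic enolate (LiN(iPr)2, THF, −78 °C) is trapped with ClP(O)(OEt)2 to give 4-[4-(benzyloxy)-2-methylphenyl]but-1-en-2-yl diethyl phosphate F8. Elimination with further LiN(iPr)2 gives 4-(benzyloxy)-1-(but-3-yn-1-yl)-2-methylbenzene F9. Zirconium-catalysed methylalumination (AlMe3, Cp2ZrCl2, CH2Cl2) gives {(1E)-4-[4-(benzyloxy)-2-methylphenyl]-2-methylbut-1-en-1-yl}dimethylalane F10. F10 is converted to the alanate with n-BuLi and hydroxymethylated with paraformaldehyde, which should give allylic alcohol 7 as the (E)-isomer only; the route is rejoined before step 5.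

Step 9 is not listed separately: it rests on direct precedent, the ratio of its C5 epimers is irrelevant, and the fallback for step 10 would replace it as well.

**Further compounds**

F1 | step 10 | 4-methoxy-2-methylphenol | COc1ccc(O)c(C)c1
F2 | step 10 | 2-iodo-4-methoxy-6-methylphenol | COc1cc(C)c(O)c(I)c1
F3 | step 10 | 4-(2-hydroxy-5-methoxy-3-methylphenyl)butan-2-one | COc1cc(C)c(O)c(CCC(C)=O)c1
F4 | step 10 | 4-methoxy-2-methyl-6-(3-methylbut-3-en-1-yl)phenol | COc1cc(C)c(O)c(CCC(C)=C)c1
F5 | step 10 | methyl 2-[(2S)-6-methoxy-2,8-dimethylchroman-2-yl]acetate | COc1cc(C)c2c(c1)CC[C@@](C)(CC(=O)OC)O2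
F6 | step 17 | {2-[(2R)-6-methoxy-2,8-dimethylchroman-2-yl]ethyl}lithium | COc1cc(C)c2c(c1)CC[C@@](C)(CC[Li])O2
F7 | step 17 | lithium B-{2-[(2R)-6-methoxy-2,8-dimethylchroman-2-yl]ethyl}-B-methoxy-9-borabicyclo[3.3.1]nonan-9-uide | COc1cc(C)c2c(c1)CC[C@@](C)(CC[B-]3(OC)C4CCCC3CCC4)O2.[Li+]
F8 | step 3 | 4-[4-(benzyloxy)-2-methylphenyl]but-1-en-2-yl diethyl phosphate | C=C(CCc1ccc(OCc2ccccc2)cc1C)OP(=O)(OCC)OCC
F9 | step 3 | 4-(benzyloxy)-1-(but-3-yn-1-yl)-2-methylbenzene | C#CCCc1ccc(OCc2ccccc2)cc1C
F10 | step 3 | {(1E)-4-[4-(benzyloxy)-2-methylphenyl]-2-methylbut-1-en-1-yl}dimethylalane | C[Al](C)/C=C(\C)CCc1ccc(OCc2ccccc2)cc1C
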